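Everything rests on disconnecting the O–C7 bond of ring B. In ring A, C7 holds both a methyl group and the ring-B oxygen and sits para to the brominated carbon C10, the pattern of a para-cresol. Ring A is therefore taken back to a phenol (OH on C10, CH3 on C7) that carries the acid chain C5–C2 on C6. A single oxidative dearomatization under a chiral trivalent-iodine catalyst bonds the carboxyl oxygen to C7. Ring B closes as a seven-membered lactone, the C7 stereocentre that relays all others is created, and C10 emerges as a ketone with C11 as its α-carbon. The precursor, 4-(5-hydroxy-2-methylphenyl)-2-methylbutanoic acid, needs two steps; nine conventional steps follow.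

Key step: step 3

**Remarks**
- **Numbering:** C1 exocyclic CHBr, C2 enol-ether carbon, C3 methyl-bearing epoxide carbon, C4 epoxide CH, C5 CH2, C6 ring-fusion CH, C7 C(CH3)–O, C8 and C9 CH2, C10 CHBr, C11 C(CH3)2. Ring A is the cyclohexane C6–C11. Ring B is the oxepane O/C2–C7.
- **Target configuration:** in these locants the target is (1E,3S,4S,6R,7R,10R). H6, H10 and the epoxide oxygen lie on one face ("top"). The C7 methyl, the C3 methyl and the equatorial C10 bromine lie on the other ("bottom"). The ring fusion is trans.
- **Catalyst:** ArI* is (R,R)-2,2'-[(2-iodo-1,3-phenylene)bis(oxy)]bis[N-(2,4,6-trimethylphenyl)propanamide], SMILES C[C@@H](Oc1cccc(O[C@H](C)C(=O)Nc2c(C)cc(C)cc2C)c1I)C(=O)Nc1c(C)cc(C)cc1C.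
- **Assumption:** the sense of induction of ArI* in a para closure cannot be predicted. Both enantiomers are equally accessible from the two lactates, so the one that gives (7R)-6 is fixed after assay of a first run.
- **Design of the side chain:** C3 is left racemic because it becomes sp2 in step 9, so compounds 4 to 14 are C3 epimer mixtures that converge. C3 and C4 stay unfunctionalized until C5=C6 is reduced, because step 5 puts carbanion character on C5, which would expel any leaving group or epoxide oxygen at C4.

Step 1
Reactants: 1 methyl 2-methylbut-3-enoate; 2 3-bromo-4-methylanisole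
Product: 4 methyl 4-(5-methoxy-2-methylphenyl)-2-methylbutanoate, via B-alkyl-9-BBN adduct 3 (not isolated)
Conditions: 9-BBN-H, THF, 0 °C to rt; then 2, PdCl2(dppf) (5 mol %), K3PO4 (3 M aq.), DMF, 60 °C
Reagents that add atoms: 9-borabicyclo[3.3.1]nonane, [H]B1C2CCCC1CCC2 (its boron unit is found in 3 only)
Why: Anti-Markovnikov hydroboration of the monosubstituted alkene puts boron on the terminal carbon (the future C5) without touching the ester, and the B-alkyl Suzuki–Miyaura coupling then forms the C5–C6 bond at the aryl bromide.

Step 2
Reactants: 4 methyl 4-(5-methoxy-2-methylphenyl)-2-methylbutanoate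
Product: 5 4-(5-hydroxy-2-methylphenyl)-2-methylbutanoic acid
Conditions: 48% aq. HBr, AcOH, reflux
Reagents that add atoms: water, O
Why: Classical aryl methyl ether cleavage and acid-catalysed ester hydrolysis run in one operation on a substrate without any other sensitive group, which frees the phenol and the acid that the key step needs.

Step 3
Reactants: 5 4-(5-hydroxy-2-methylphenyl)-2-methylbutanoic acid
Product: 6 (7R)-dienone lactone (4-acyloxy-4-methylcyclohexa-2,5-dienone fused through C6–C7 to the seven-membered lactone; C3 epimers)
Conditions: ArI* (15 mol %), purified mCPBA (1.3 equiv, slow addition), CH2Cl2/(CF3)2CHOH 9:1, 5 mM, −20 °C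
Reagents that add atoms: none
Why: Proposed new method: mCPBA raises the iodoarene to trivalent iodine, the phenol oxygen of 5 displaces a ligand, and the C2 carboxyl oxygen adds to C7 while the C10–O–I linkage breaks and the iodoarene is released, so that ring A loses two electrons and becomes a cross-conjugated dienone. The closest known reaction types are trivalent-iodine or anodic para-dearomatization of 4-alkylphenols with carboxylic acid capture and chiral-iodoarene-catalysed dearomative spirolactonization, neither of which has been shown for an enantioselective, ring-fused seven-membered closure. Ring B closes in a 7-exo-trig sense relative to C7=C8, helped by the two sp2 atoms C6 and C7 already in the forming ring and by the C3 branch. C7, the only new stereocentre, is controlled by the folded amide arms of the iodine-bound catalyst, which cover one face of ring A so that the tether must swing in from the other. The step needs para (C7) over ortho (C11, C9) attack, secured by the C7 methyl, which localizes the developing positive charge at the para carbon, and by the bulk of the iodanyl oxygen next to the ortho carbons; it also needs internal over external capture, secured by high dilution and the non-nucleophilic fluoro alcohol.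

Step 4
Reactants: 6 (7R)-dienone lactone
Product: 7 (7R)-enone lactone (C8–C9 saturated; C6=C11 retained)
Conditions: H2 (1 atm), RhCl(PPh3)3 (10 mol %), toluene/EtOH 1:1, rt
Reagents that add atoms: none
Why: Homogeneous rhodium-catalysed hydrogenation discriminates by substitution, so the disubstituted C8=C9 bond is saturated and the trisubstituted C6=C11 bond stays, as in the known change of 1,4-dien-3-ones into 4-en-3-ones, and no heterogeneous metal is present that could cleave C7–O and rearomatize ring A.

Step 5
Reactants: 7 (7R)-enone lactone
Product: 9 (7R)-11,11-dimethyl β,γ-unsaturated keto lactone (C5=C6), via C11-monomethyl ketone 8 (not isolated)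
Conditions: KOt-Bu (2.3 equiv), MeI (6 equiv), t-BuOH/THF, 0 °C to rt
Reagents that add atoms: iodomethane, CI
Why: Deconjugative α,α-dialkylation of an enone, in which tert-butoxide removes a γ-proton from C5, the extended dienolate is methylated at its α-carbon C11, the doubly activated C11–H of 8 is removed and methylated again so that the alkene is parked at C5=C6, and the far less acidic tertiary C3–H of the lactone is at most epimerized.

Step 6
Reactants: 9 (7R)-11,11-dimethyl β,γ-unsaturated keto lactone
Product: 10 (6R,7R)-saturated keto lactone (trans-fused)
Conditions: H2 (50 bar), [Ir(cod)(PCy3)(py)]PF6 (5 mol %), CH2Cl2, rt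
Reagents that add atoms: none
Why: Cationic iridium-catalysed hydrogenation reduces hindered trisubstituted alkenes without hydrogenolysis of the allylic C7–O bond, and because allylic strain keeps the C7 oxygen in the alkene plane and the C7 methyl axial, the bottom face is closed by the syn-axial C7 and C11 methyl groups, so hydrogen enters from the top and sets 6R (H6 anti to the C7 methyl).

Step 7
Reactants: 10 (6R,7R)-saturated keto lactone
Product: 11 (6R,7R,10S)-axial C10 alcohol
Conditions: LiBH(s-Bu)3, THF, −78 °C; then H2O
Reagents that add atoms: none
Why: Bulky trialkylborohydride reduction of a cyclohexanone, in which hydride arrives along the equatorial trajectory as with 4,4-dimethyl-3-oxo terpenoids and gives the axial (top-face) 10S alcohol, while the hindered lactone is not reduced at −78 °C.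

Step 8
Reactants: 11 (6R,7R,10S)-axial C10 alcohol
Product: 12 (6R,7R,10R)-bromo lactone (equatorial bromine)
Conditions: CBr4, PPh3, 2,6-lutidine, toluene, 0 to 60 °C
Reagents that add atoms: carbon tetrabromide, BrC(Br)(Br)Br
Why: Appel reaction, in which bromide displaces the axial oxyphosphonium group from the equatorial side by SN2 with inversion to give the equatorial 10R bromide, the non-polar buffered medium disfavouring the ionization that leads to methyl shift or elimination at this neopentyl-type centre.

Step 9
Reactants: 12 (6R,7R,10R)-bromo lactone
Product: 15 (6R,7R,10R)-α-methyl-α,β-unsaturated bromo lactone (C3=C4), via C3 phenylselenide 13 (not isolated), via C3 selenoxide 14 (not isolated)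
Conditions: LDA, THF, −78 °C; PhSeBr, −78 °C; then 30% H2O2, 0 °C to rt
Reagents that add atoms: phenylselenyl bromide, Br[Se]c1ccccc1; hydrogen peroxide, OO (selenium and the extra oxygen are found in 13 and 14 only)
Why: Selenoxide syn-elimination, in which the lactone enolate is selenenylated at C3 and the selenoxide eliminates preferentially toward the ring hydrogen at C4 to give the more substituted conjugated endocyclic alkene (any exocyclic methylene isomer is removed by chromatography), while the equatorial bromide has no antiperiplanar hydrogen and survives the base.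

Step 10
Reactants: 15 (6R,7R,10R)-α-methyl-α,β-unsaturated bromo lactone
Product: 16 (3S,4S,6R,7R,10R)-epoxy lactone
Conditions: dimethyldioxirane (excess), acetone/CH2Cl2, rt
Reagents that add atoms: dimethyldioxirane, CC1(C)OO1
Why: Dioxirane epoxidation of an α-methyl enoate under neutral conditions, in which the nearly planar O–C2–C3=C4–C5 segment of ring B is shielded from below by the axial C7 methyl, so oxygen should be transferred to the top face, syn to H6, which sets 3S and 4S.

Step 11
Reactants: 16 (3S,4S,6R,7R,10R)-epoxy lactone
Product: 17 (3S,4S,6R,7R,10R)-2-(dibromomethylidene) epoxy oxepane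
Conditions: [Ph3PCHBr2]Br, KOt-Bu, THF, 0 °C (ylide pre-formed); then 16, rt to reflux
Reagents that add atoms: (dibromomethyl)triphenylphosphonium bromide, BrC(Br)[P+](c1ccccc1)(c1ccccc1)c1ccccc1.[Br-]
Why: Wittig-type dibromomethylenation (Ramirez olefination) of a lactone carbonyl, known for α-oxygenated lactones, with the ylide Ph3P=CBr2 pre-formed from its salt so that neither Ph3PBr2 nor free base meets the epoxide, and with the α-oxygen raising the electrophilicity of C2.

Step 12
Reactants: 17 (3S,4S,6R,7R,10R)-2-(dibromomethylidene) epoxy oxepane
Product: 18 target CNP0375295.2, (1E,3S,4S,6R,7R,10R)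
Conditions: Bu3SnH (1.05 equiv), Pd(PPh3)4 (5 mol %), toluene, 0 °C to rt
Reagents that add atoms: none
Why: Palladium-catalysed hydrogenolysis of a 1,1-dibromoalkene with a tin hydride, in which zerovalent palladium inserts faster into the less hindered C–Br bond (cis to the ring oxygen, trans to the fully substituted C3) and hydride transfer with retention leaves the bromine cis to C3, that is the E alkene, while the secondary C10 bromide is inert without a radical initiator.

**Compound list**
1 | methyl 2-methylbut-3-enoate (racemic) | C=CC(C)C(=O)OC | starting material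
2 | 3-bromo-4-methylanisole (2-bromo-4-methoxy-1-methylbenzene) | COc1ccc(C)c(Br)c1 | starting material
3 | methyl 4-(9-borabicyclo[3.3.1]nonan-9-yl)-2-methylbutanoate | COC(=O)C(C)CCB1C2CCCC1CCC2 | intermediate
4 | methyl 4-(5-methoxy-2-methylphenyl)-2-methylbutanoate | COC(=O)C(C)CCc1cc(OC)ccc1C | intermediate
5 | 4-(5-hydroxy-2-methylphenyl)-2-methylbutanoic acid | Cc1ccc(O)cc1CCC(C)C(=O)O | intermediate
6 | (9aR)-3,9a-dimethyl-3,4,5,9a-tetrahydro-1-benzoxepine-2,7-dione; dienone lactone, 7R in chain numbering, C3 epimers | CC1CCC2=CC(=O)C=C[C@@]2(C)OC1=O | intermediate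
7 | enone lactone, 7R, C8–C9 saturated, C6=C11 | CC1CCC2=CC(=O)CC[C@@]2(C)OC1=O | intermediate
8 | C11-monomethyl β,γ-unsaturated keto lactone, 7R, C5=C6 | CC1C(=O)CC[C@@]2(C)OC(=O)C(C)CC=C12 | intermediate
9 | 11,11-dimethyl β,γ-unsaturated keto lactone, 7R, C5=C6 | CC1(C)C(=O)CC[C@@]2(C)OC(=O)C(C)CC=C12 | intermediate
10 | trans-fused saturated keto lactone, 6R,7R | CC1(C)C(=O)CC[C@@]2(C)OC(=O)C(C)CC[C@H]12 | intermediate
11 | axial C10 alcohol, 6R,7R,10S | CC1(C)[C@@H](O)CC[C@@]2(C)OC(=O)C(C)CC[C@H]12 | intermediate
12 | equatorial C10 bromide, saturated lactone, 6R,7R,10R | CC1(C)[C@H](Br)CC[C@@]2(C)OC(=O)C(C)CC[C@H]12 | intermediate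
13 | C3-(phenylselanyl) bromo lactone | CC1(C)[C@H](Br)CC[C@@]2(C)OC(=O)C(C)([Se]c3ccccc3)CC[C@H]12 | intermediate
14 | C3-(phenylseleninyl) bromo lactone | CC1(C)[C@H](Br)CC[C@@]2(C)OC(=O)C(C)([Se](=O)c3ccccc3)CC[C@H]12 | intermediate
15 | α-methyl-α,β-unsaturated bromo lactone (C3=C4), 6R,7R,10R | CC1(C)[C@H](Br)CC[C@@]2(C)OC(=O)C(C)=CC[C@H]12 | intermediate
16 | epoxy lactone, 3S,4S,6R,7R,10R (epoxide oxygen syn to H6) | CC1(C)[C@H](Br)CC[C@@]2(C)OC(=O)[C@@]3(C)O[C@H]3C[C@H]12 | intermediate
17 | 2-(dibromomethylidene) epoxy oxepane, 3S,4S,6R,7R,10R | CC1(C)[C@H](Br)CC[C@@]2(C)OC(=C(Br)Br)[C@@]3(C)O[C@H]3C[C@H]12 | intermediate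
18 | CNP0375295.2, (1E,3S,4S,6R,7R,10R) | CC1(C)[C@H](Br)CC[C@@]2(C)O/C(=C/Br)[C@@]3(C)O[C@H]3C[C@H]12 | target

Total step count: 12. Longest linear sequence: 12 steps (from 1 or 2 to 18).

**Steps most likely to fail**

1. **Step 3.**
   - What may go wrong: outside nucleophiles may capture the oxidized ring before the seven-membered ring can close. Attack at the ortho carbon C11 may be followed by rearomatization and over-oxidation. Face discrimination may be weak because the chiral iodine centre is far from C7.
   - Fallback (known chemistry), from 5 back to 6: the O–C7 bond and the acyl–O bond are made in separate, established operations. Hydroxylative dearomatization of the 4-alkylphenol with PhI(OAc)2 in MeCN/H2O at 0 °C should give the para-quinol acid F1. Shiina lactonization (2-methyl-6-nitrobenzoic anhydride, DMAP, high dilution, CH2Cl2) should acylate the tertiary quinol hydroxyl to give the racemic dienone lactone F2. DBU then equilibrates C3 to simplify the mixture. Preparative chromatography on a chiral stationary phase should deliver the 7R enantiomer, which is 6.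

2. **Step 11.**
   - What may go wrong: the bulky ylide may add slowly to a carbonyl flanked by two fully substituted carbons, and opening of the epoxide may take over on prolonged heating.
   - Fallback, from 16 back to 17: the C1=C2 bond is made with a small titanium carbene instead of a phosphorus ylide. Petasis methylenation (Cp2TiMe2, toluene, 70 °C, dark) should give the exocyclic enol ether F3. Bromine addition (Br2, CH2Cl2, −78 °C) should give the 1,2-dibromide F4, which loses HBr on addition of DBU to give the bromomethylidene compound F5 as an E/Z mixture. A second bromine addition gives the tribromide F6, and DBU elimination lets both isomers converge on 17. The alkene geometry is therefore still set in step 12.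

3. **Step 8.**
   - What may go wrong: the activated axial alcohol may ionize, with loss of the antiperiplanar C9 hydrogen or a 1,2-shift of the antiperiplanar axial C11 methyl in place of substitution.
   - Fallback, from 10 back to 12, bypassing 11: C10 is set by C–H rather than C–Br bond formation. (PhO)3P, Br2 and Et3N (CH2Cl2, −60 °C to reflux) should convert the ketone into the vinyl bromide F7 (C9=C10). Hydrogen-atom-transfer hydrogenation follows (Mn(dpm)3 cat., PhSiH3, t-BuOOH, i-PrOH, rt), a method that preserves vinylic halogen. It should add hydrogen to C9 and then deliver hydrogen to the α-bromo radical at C10 from the top (axial) face, away from the axial C11 methyl, to give the equatorial bromide 12.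

Further compounds
F1 | step 3 | 4-(6-hydroxy-6-methyl-3-oxocyclohexa-1,4-dien-1-yl)-2-methylbutanoic acid (racemic para-quinol acid) | CC(CCC1=CC(=O)C=CC1(C)O)C(=O)O
F2 | step 3 | racemic dienone lactone (both C7 configurations) | CC1CCC2=CC(=O)C=CC2(C)OC1=O
F3 | step 11 | 2-methylidene epoxy oxepane (exocyclic enol ether), 3S,4S,6R,7R,10R | CC1(C)[C@H](Br)CC[C@@]2(C)OC(=C)[C@@]3(C)O[C@H]3C[C@H]12
F4 | step 11 | 2-bromo-2-(bromomethyl) adduct of F3 (C2 unassigned) | CC1(C)[C@H](Br)CC[C@@]2(C)OC(Br)(CBr)[C@@]3(C)O[C@H]3C[C@H]12
F5 | step 11 | 2-(bromomethylidene) epoxy oxepane, E/Z mixture | CC1(C)[C@H](Br)CC[C@@]2(C)OC(=CBr)[C@@]3(C)O[C@H]3C[C@H]12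
F6 | step 11 | 2-bromo-2-(dibromomethyl) adduct of F5 (C2 unassigned) | CC1(C)[C@H](Br)CC[C@@]2(C)OC(Br)(C(Br)Br)[C@@]3(C)O[C@H]3C[C@H]12
F7 | step 8 | C10 vinyl bromide (C9=C10), 6R,7R | CC1(C)C(Br)=CC[C@@]2(C)OC(=O)C(C)CC[C@H]12
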